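**Retrosynthetic overview**

1. The target is a trans-fused daucane. The cyclopentane is C1(quaternary, Me)–C2–C3–C4(OH, iPr)–C5(H); the cycloheptene is C1–C5–C6(O-anisoyl)–C7–C8(Me)=C9–C10(OAc). The C10 acetate, the C6 anisoate and the C6 carbinol (hydroxyl-directed reduction) lead back to a C6 ketone carrying the C4 tertiary aldol.
2. Key disconnection: the cyclopentane is cut at C1–C2 and C4–C5 at once. This is a formal [3+2] union of a cyclohepta-2,5-dienone (C6=O, C5=C1) with C2–C3–C4 as a zinc homoenolate, released by strain-driven opening of 1-isopropylcyclopropanol. Both new bonds end at fully substituted carbons (C1 and C4).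
3. Enabling feature: C4–OH and C6–O are 1,3-related across C5 (aldol retron) and C1 is β to C6 (conjugate-addition retron), so C2–C3–C4(O) is exactly a ketone homoenolate. The C10 oxygen on the carbon next to C1 steers the face of attack.
4. Ring order: a dihydropyranone (temporary ring; ring-closing metathesis fixes the Z C8=C9 alkene), then the seven-membered ring (second ring-closing metathesis), then the cyclopentane last.
5. Stereocontrol: C10 comes from a lipase-resolved carbinol and controls C1; C5 and C4 follow from a reversible aldol; C6 from directed reduction.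

Key step: step 10

Remark: daucane numbering as in line 1 is used throughout; β is the face of the C1 methyl group; compounds 2 and 12 are treated as not purchasable and are made.

**Route**

Step 1
Reactants: 1 methacrolein (2-methylprop-2-enal)
Product: 2 rac-2-methylpenta-1,4-dien-3-ol
Conditions: CH2=CHMgBr, THF, −78 → 0 °C; aq NH4Cl
Reagents that add atoms: vinylmagnesium bromide, C=C[Mg]Br
Why: Grignard 1,2-addition to the enal gives the racemic bis-allylic carbinol; no stereocontrol is needed because step 2 resolves it.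

Step 2
Reactants: 2 rac-2-methylpenta-1,4-dien-3-ol
Product: 3 (S)-2-methylpenta-1,4-dien-3-ol
Conditions: immobilised Candida antarctica lipase B, vinyl acetate, MTBE, rt, run past half conversion; separation from the acetate
Reagents that add atoms: none
Why: Lipase-catalysed kinetic resolution by transesterification; by the empirical size rule for secondary alcohols (vinyl as the small group, isopropenyl as the large group) the (R)-alcohol should be acylated, leaving the (S)-alcohol that carries the C10 configuration of the target.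

Step 3
Reactants: 3 (S)-2-methylpenta-1,4-dien-3-ol; 4 3-methylbut-3-enoic acid
Product: 5 (S)-2-methylpenta-1,4-dien-3-yl 3-methylbut-3-enoate
Conditions: DIC, DMAP (cat.), CH2Cl2, 0 °C
Reagents that add atoms: none
Why: Steglich esterification under mild, cold conditions should leave the carbinol centre untouched and limit migration of the β,γ-double bond of the acid.

Step 4
Reactants: 5 (S)-2-methylpenta-1,4-dien-3-yl 3-methylbut-3-enoate
Product: 6 (S)-4-methyl-6-(prop-1-en-2-yl)-3,6-dihydro-2H-pyran-2-one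
Conditions: second-generation Grubbs catalyst RuCl2(=CHPh)(SIMes)(PCy3) (cat.; SIMes = 1,3-dimesitylimidazolin-2-ylidene), CH2Cl2, high dilution, 40 °C
Reagents that add atoms: none
Why: Ring-closing metathesis between the vinyl group and the methallyl unit gives the six-membered lactone, whose ring forces the trisubstituted C8=C9 alkene to be Z; closure onto the isopropenyl group would need a tetrasubstituted alkene and should not compete.

Step 5
Reactants: 6 (S)-4-methyl-6-(prop-1-en-2-yl)-3,6-dihydro-2H-pyran-2-one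
Product: 7 (S,Z)-5-hydroxy-N-methoxy-N,3,6-trimethylhepta-3,6-dienamide
Conditions: MeNH(OMe)·HCl, AlMe3, CH2Cl2, 0 °C → rt; aq KNaC4H4O6 (potassium sodium tartrate)
Reagents that add atoms: N,O-dimethylhydroxylamine hydrochloride, CNOC.Cl
Why: Weinreb aminolysis of the lactone with the weakly basic aluminium amide opens the temporary ring at the acyl carbon and keeps the Z alkene and the carbinol centre.

Step 6
Reactants: 7 (S,Z)-5-hydroxy-N-methoxy-N,3,6-trimethylhepta-3,6-dienamide
Product: 8 (S,Z)-5-[(tert-butyldimethylsilyl)oxy]-N-methoxy-N,3,6-trimethylhepta-3,6-dienamide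
Conditions: TBSCl, imidazole, DMF, rt (directly on crude 7)
Reagents that add atoms: tert-butyldimethylsilyl chloride, CC(C)(C)[Si](C)(C)Cl
Why: Silyl ether formation blocks relactonisation and installs the bulky C10 substituent that later directs the conjugate addition.

Step 7
Reactants: 8 (S,Z)-5-[(tert-butyldimethylsilyl)oxy]-N-methoxy-N,3,6-trimethylhepta-3,6-dienamide
Product: 9 (S,Z)-7-[(tert-butyldimethylsilyl)oxy]-5,8-dimethylnona-1,5,8-trien-3-one
Conditions: CH2=CHMgBr, THF, −20 → 0 °C; poured into cold aq NH4Cl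
Reagents that add atoms: vinylmagnesium bromide, C=C[Mg]Br
Why: Weinreb ketone synthesis; the chelated tetrahedral intermediate prevents over-addition, and the inverse quench keeps the liberated amine from adding to the vinyl ketone.

Step 8
Reactants: 9 (S,Z)-7-[(tert-butyldimethylsilyl)oxy]-5,8-dimethylnona-1,5,8-trien-3-one
Product: 10 (S)-4-[(tert-butyldimethylsilyl)oxy]-3,6-dimethylcyclohepta-2,5-dien-1-one
Conditions: second-generation Hoveyda–Grubbs catalyst RuCl2(=CH-C6H4-2-OiPr)(SIMes) (cat.), toluene, high dilution, 80 °C; chromatography on Et3N-deactivated silica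
Reagents that add atoms: none
Why: Ring-closing metathesis of the vinyl ketone with the isopropenyl group closes the seven-membered ring as the β-methyl enone (C5=C1); the Z C8=C9 alkene already holds the two termini close together.

Step 9
Reactants: 11 methyl 2-methylpropanoate
Product: 12 1-(propan-2-yl)cyclopropan-1-ol
Conditions: EtMgBr, Ti(OiPr)4 (cat.), Et2O/THF, rt; aq NH4Cl
Reagents that add atoms: ethylmagnesium bromide, CC[Mg]Br
Why: Kulinkovich cyclopropanation of the ester by the titanacyclopropane formed from EtMgBr gives the strained three-carbon unit C2–C3–C4 with the isopropyl group and the oxygen already on C4.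

Step 10
Reactants: 10 (S)-4-[(tert-butyldimethylsilyl)oxy]-3,6-dimethylcyclohepta-2,5-dien-1-one; 12 1-(propan-2-yl)cyclopropan-1-ol
Product: 16 (3R,3aR,8S,8aS)-8-[(tert-butyldimethylsilyl)oxy]-3-hydroxy-6,8a-dimethyl-3-(propan-2-yl)-2,3,3a,5,8,8a-hexahydroazulen-4(1H)-one, via bis(4-methyl-3-oxopentyl)zinc 13 (not isolated), via zinc enolate 14 (not isolated), via zinc aldolate 15 (not isolated)
Conditions: Et2Zn (0.5 equiv per 12), THF, 0 °C → rt; then (CuOTf)2·C6H6 (cat.), SIMes·HCl (cat.), 10, −30 °C → rt, kept at rt to equilibrate; aq NH4Cl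
Reagents that add atoms: none
Why: Proposed new method: Et2Zn converts the strained cyclopropanol 12, by O–H deprotonation and C–C ring opening, into the zinc homoenolate 13; its β-carbon (C2) is transferred by the carbene-ligated monovalent copper catalyst to the enone β-carbon C1 of 10, and the zinc enolate 14 so formed (C5=C6–O–Zn) adds through C5 to the isopropyl ketone carbonyl (C4) that arrived with the nucleophile, so that C1–C2, C4–C5 and the cyclopentane are made in one flask. The closest known reaction types are the copper-catalysed conjugate addition of dialkylzinc reagents to β-substituted cyclic enones (quaternary centres), the conjugate addition of cyclopropanol-derived zinc homoenolates to enones, and the intramolecular aldol trapping of zinc enolates from conjugate addition by a ketone; their combination as a [3+2] annulation on a β,β-disubstituted dienone has not been shown. The ring closes in a 5-(enolexo)-exo-trig aldol mode. C1 is set by substrate control, the reagent entering anti to the neighbouring C10 silyloxy group so that the methyl group ends cis to C10–O. C5 and C4 are set under thermodynamic control: the tertiary zinc aldolate can revert by retro-aldol to 14 and reclose, which should funnel the material to the trans-fused aldolate 15, in which zinc bridges O4 and the C6 carbonyl oxygen (O4 syn to C6, isopropyl anti to C6 and to the angular methyl). The step needs 1,4- instead of 1,2-addition without loss of silanol (soft copper–zinc reagent, no strong base, a single enone β-carbon in 10) and reaction only through the C5 enolate (it is born at C5 and no free base is present, so C7 and the skipped C8=C9 alkene are not touched).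

Step 11
Reactants: 16 (3R,3aR,8S,8aS)-8-[(tert-butyldimethylsilyl)oxy]-3-hydroxy-6,8a-dimethyl-3-(propan-2-yl)-2,3,3a,5,8,8a-hexahydroazulen-4(1H)-one
Product: 17 (3R,3aS,4S,8S,8aS)-8-[(tert-butyldimethylsilyl)oxy]-6,8a-dimethyl-3-(propan-2-yl)-1,2,3,3a,4,5,8,8a-octahydroazulene-3,4-diol
Conditions: Me4NBH(OAc)3, MeCN/AcOH, −20 → 0 °C
Reagents that add atoms: none
Why: Hydroxyl-directed (Saksena–Evans) reduction; the C4 hydroxyl exchanges onto boron and delivers hydride to the β-face of the C6 carbonyl, the face on which C4–O lies, which should give the 6α-alcohol.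

Step 12
Reactants: 17 (3R,3aS,4S,8S,8aS)-8-[(tert-butyldimethylsilyl)oxy]-6,8a-dimethyl-3-(propan-2-yl)-1,2,3,3a,4,5,8,8a-octahydroazulene-3,4-diol
Product: 18 (3R,3aS,4S,8S,8aS)-8-[(tert-butyldimethylsilyl)oxy]-3-hydroxy-6,8a-dimethyl-3-(propan-2-yl)-1,2,3,3a,4,5,8,8a-octahydroazulen-4-yl 4-methoxybenzoate
Conditions: 4-MeOC6H4COCl, pyridine, DMAP (cat.), CH2Cl2, 0 °C → rt
Reagents that add atoms: 4-methoxybenzoyl chloride, COc1ccc(cc1)C(Cl)=O
Why: DMAP-catalysed acylation takes the secondary C6 hydroxyl; the tertiary C4 hydroxyl is too hindered to react under these conditions.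

Step 13
Reactants: 18 (3R,3aS,4S,8S,8aS)-8-[(tert-butyldimethylsilyl)oxy]-3-hydroxy-6,8a-dimethyl-3-(propan-2-yl)-1,2,3,3a,4,5,8,8a-octahydroazulen-4-yl 4-methoxybenzoate
Product: 19 (3R,3aS,4S,8S,8aS)-3,8-dihydroxy-6,8a-dimethyl-3-(propan-2-yl)-1,2,3,3a,4,5,8,8a-octahydroazulen-4-yl 4-methoxybenzoate
Conditions: HF·pyridine, pyridine, THF, 0 °C → rt
Reagents that add atoms: none
Why: Fluoride-mediated desilylation under buffered, non-basic conditions frees the C10 hydroxyl without acyl migration or ester cleavage.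

Step 14
Reactants: 19 (3R,3aS,4S,8S,8aS)-3,8-dihydroxy-6,8a-dimethyl-3-(propan-2-yl)-1,2,3,3a,4,5,8,8a-octahydroazulen-4-yl 4-methoxybenzoate
Product: 20 (3R,3aS,4S,8S,8aS)-8-(acetyloxy)-3-hydroxy-6,8a-dimethyl-3-(propan-2-yl)-1,2,3,3a,4,5,8,8a-octahydroazulen-4-yl 4-methoxybenzoate
Conditions: Ac2O, pyridine, DMAP (cat.), CH2Cl2, rt
Reagents that add atoms: acetic anhydride, CC(=O)OC(C)=O
Why: Acetylation of the secondary allylic C10 hydroxyl with a limited amount of anhydride leaves the tertiary C4 hydroxyl free and gives the target.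

**Compound list**

1 | methacrolein (2-methylprop-2-enal) | C=C(C)C=O | starting material
2 | rac-2-methylpenta-1,4-dien-3-ol | C=CC(O)C(C)=C | intermediate
3 | (S)-2-methylpenta-1,4-dien-3-ol | C=C[C@H](O)C(C)=C | intermediate
4 | 3-methylbut-3-enoic acid | C=C(C)CC(=O)O | starting material
5 | (S)-2-methylpenta-1,4-dien-3-yl 3-methylbut-3-enoate | C=C[C@H](OC(=O)CC(C)=C)C(C)=C | intermediate
6 | (S)-4-methyl-6-(prop-1-en-2-yl)-3,6-dihydro-2H-pyran-2-one | CC1=C[C@H](OC(=O)C1)C(C)=C | intermediate
7 | (S,Z)-5-hydroxy-N-methoxy-N,3,6-trimethylhepta-3,6-dienamide | CON(C)C(=O)C/C(C)=C\[C@H](O)C(C)=C | intermediate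
8 | (S,Z)-5-[(tert-butyldimethylsilyl)oxy]-N-methoxy-N,3,6-trimethylhepta-3,6-dienamide | CON(C)C(=O)C/C(C)=C\[C@H](O[Si](C)(C)C(C)(C)C)C(C)=C | intermediate
9 | (S,Z)-7-[(tert-butyldimethylsilyl)oxy]-5,8-dimethylnona-1,5,8-trien-3-one | C=CC(=O)C/C(C)=C\[C@H](O[Si](C)(C)C(C)(C)C)C(C)=C | intermediate
10 | (S)-4-[(tert-butyldimethylsilyl)oxy]-3,6-dimethylcyclohepta-2,5-dien-1-one | CC1=C[C@H](O[Si](C)(C)C(C)(C)C)C(C)=CC(=O)C1 | intermediate
11 | methyl 2-methylpropanoate | COC(=O)C(C)C | starting material
12 | 1-(propan-2-yl)cyclopropan-1-ol | CC(C)C1(O)CC1 | intermediate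
13 | bis(4-methyl-3-oxopentyl)zinc (zinc homoenolate) | CC(C)C(=O)CC[Zn]CCC(=O)C(C)C | intermediate
14 | (4-methyl-3-oxopentyl)zinc enolate of the 1,4-adduct: O-zinc (1S,7S)-7-[(tert-butyldimethylsilyl)oxy]-1,5-dimethyl-1-(4-methyl-3-oxopentyl)cyclohepta-2,5-dien-3-olate | CC(C)C(=O)CC[Zn]OC1=C[C@](C)(CCC(=O)C(C)C)[C@@H](O[Si](C)(C)C(C)(C)C)C=C(C)C1 | intermediate
15 | (4-methyl-3-oxopentyl)zinc alkoxide (at O4) of 16 | O=C1CC(C)=C[C@H](O[Si](C)(C)C(C)(C)C)[C@@]2(C)CC[C@@](O[Zn]CCC(=O)C(C)C)(C(C)C)[C@H]12 | intermediate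
16 | (3R,3aR,8S,8aS)-8-[(tert-butyldimethylsilyl)oxy]-3-hydroxy-6,8a-dimethyl-3-(propan-2-yl)-2,3,3a,5,8,8a-hexahydroazulen-4(1H)-one | O=C1CC(C)=C[C@H](O[Si](C)(C)C(C)(C)C)[C@@]2(C)CC[C@@](O)(C(C)C)[C@H]12 | intermediate
17 | (3R,3aS,4S,8S,8aS)-8-[(tert-butyldimethylsilyl)oxy]-6,8a-dimethyl-3-(propan-2-yl)-1,2,3,3a,4,5,8,8a-octahydroazulene-3,4-diol | O[C@H]1CC(C)=C[C@H](O[Si](C)(C)C(C)(C)C)[C@@]2(C)CC[C@@](O)(C(C)C)[C@H]12 | intermediate
18 | (3R,3aS,4S,8S,8aS)-8-[(tert-butyldimethylsilyl)oxy]-3-hydroxy-6,8a-dimethyl-3-(propan-2-yl)-1,2,3,3a,4,5,8,8a-octahydroazulen-4-yl 4-methoxybenzoate | COc1ccc(cc1)C(=O)O[C@H]1CC(C)=C[C@H](O[Si](C)(C)C(C)(C)C)[C@@]2(C)CC[C@@](O)(C(C)C)[C@H]12 | intermediate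
19 | (3R,3aS,4S,8S,8aS)-3,8-dihydroxy-6,8a-dimethyl-3-(propan-2-yl)-1,2,3,3a,4,5,8,8a-octahydroazulen-4-yl 4-methoxybenzoate | COc1ccc(cc1)C(=O)O[C@H]1CC(C)=C[C@H](O)[C@@]2(C)CC[C@@](O)(C(C)C)[C@H]12 | intermediate
20 | (3R,3aS,4S,8S,8aS)-8-(acetyloxy)-3-hydroxy-6,8a-dimethyl-3-(propan-2-yl)-1,2,3,3a,4,5,8,8a-octahydroazulen-4-yl 4-methoxybenzoate | COc1ccc(C(=O)O[C@H]2CC(C)=C[C@H](OC(C)=O)[C@@]3(C)CC[C@@](O)(C(C)C)[C@H]23)cc1 | target

**Step count and risks**

Total steps: 14. Longest linear sequence: 13 (steps 1–8 and 10–14); step 9 is a one-step branch.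

Steps most likely to fail:

1. Step 10 (proposed new method). Transfer of the homoenolate to the fully substituted, silyloxy-flanked β-carbon may be too slow, so that 1,2-addition or loss of silanol from 10 (aromatisation to the tropone) takes over. The aldolate may also fail to equilibrate and stay cis-fused. The fallback uses known chemistry, sets out from 10 and returns at 16. Cyclopropanol 12 is opened with N-bromosuccinimide to 1-bromo-4-methylpentan-3-one F1, which is ketalised (ethylene glycol, TsOH) to 2-(2-bromoethyl)-2-(propan-2-yl)-1,3-dioxolane F2 and converted with Mg in THF into {2-[2-(propan-2-yl)-1,3-dioxolan-2-yl]ethyl}magnesium bromide F3. CuBr·SMe2-catalysed, TMSCl-accelerated conjugate addition of F3 to 10 (anti to the silyloxy group), followed by hydrolytic work-up, gives the ketal ketone (3S,4S)-4-[(tert-butyldimethylsilyl)oxy]-3,6-dimethyl-3-{2-[2-(propan-2-yl)-1,3-dioxolan-2-yl]ethyl}cyclohept-5-en-1-one F4. PPTS in wet acetone unmasks the diketone (3S,4S)-4-[(tert-butyldimethylsilyl)oxy]-3,6-dimethyl-3-(4-methyl-3-oxopentyl)cyclohept-5-en-1-one F5, which is closed in a separate, equilibrating aldol step (catalytic KOt-Bu, t-BuOH/THF, 0 °C) to 16.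

2. Step 8. Loading of the ruthenium carbene may be slow on both the electron-poor vinyl ketone and the hindered isopropenyl group next to the silyloxy carbon, so that oligomerisation or double-bond migration wins. The fallback sets out from 8 and returns at 10, doing the metathesis at the alcohol oxidation level. Amide 8 is reduced with i-Bu2AlH at −78 °C to (S,Z)-5-[(tert-butyldimethylsilyl)oxy]-3,6-dimethylhepta-3,6-dienal F6. Vinylmagnesium bromide gives (5Z,7S)-7-[(tert-butyldimethylsilyl)oxy]-5,8-dimethylnona-1,5,8-trien-3-ol F7 as a mixture of carbinol epimers. Its unhindered vinyl carbinol should initiate ring-closing metathesis readily, giving (4S)-4-[(tert-butyldimethylsilyl)oxy]-3,6-dimethylcyclohepta-2,5-dien-1-ol F8. Allylic oxidation with MnO2 then gives 10.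

3. Step 11. The tertiary C4 hydroxyl may exchange onto boron too slowly, so that hydride is not delivered intramolecularly and arrives, if at all, from the open α-face. The fallback sets out from 16 and returns at 18, using inversion instead of delivery. NaBH4 in MeOH at −20 °C should reduce from the α-face to the C6 epimer (3R,3aS,4R,8S,8aS)-8-[(tert-butyldimethylsilyl)oxy]-6,8a-dimethyl-3-(propan-2-yl)-1,2,3,3a,4,5,8,8a-octahydroazulene-3,4-diol F9. Mitsunobu esterification of F9 with 4-methoxybenzoic acid (PPh3, DIAD) inverts C6 and gives 18 directly.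

Further compounds
F1 | step 10 | 1-bromo-4-methylpentan-3-one | BrCCC(=O)C(C)C
F2 | step 10 | 2-(2-bromoethyl)-2-(propan-2-yl)-1,3-dioxolane | BrCCC1(C(C)C)OCCO1
F3 | step 10 | {2-[2-(propan-2-yl)-1,3-dioxolan-2-yl]ethyl}magnesium bromide | Br[Mg]CCC1(C(C)C)OCCO1
F4 | step 10 | (3S,4S)-4-[(tert-butyldimethylsilyl)oxy]-3,6-dimethyl-3-{2-[2-(propan-2-yl)-1,3-dioxolan-2-yl]ethyl}cyclohept-5-en-1-one | O=C1C[C@](C)(CCC2(C(C)C)OCCO2)[C@@H](O[Si](C)(C)C(C)(C)C)C=C(C)C1
F5 | step 10 | (3S,4S)-4-[(tert-butyldimethylsilyl)oxy]-3,6-dimethyl-3-(4-methyl-3-oxopentyl)cyclohept-5-en-1-one | O=C1C[C@](C)(CCC(=O)C(C)C)[C@@H](O[Si](C)(C)C(C)(C)C)C=C(C)C1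
F6 | step 8 | (S,Z)-5-[(tert-butyldimethylsilyl)oxy]-3,6-dimethylhepta-3,6-dienal | O=CC/C(C)=C\[C@H](O[Si](C)(C)C(C)(C)C)C(C)=C
F7 | step 8 | (5Z,7S)-7-[(tert-butyldimethylsilyl)oxy]-5,8-dimethylnona-1,5,8-trien-3-ol (carbinol epimers) | C=CC(O)C/C(C)=C\[C@H](O[Si](C)(C)C(C)(C)C)C(C)=C
F8 | step 8 | (4S)-4-[(tert-butyldimethylsilyl)oxy]-3,6-dimethylcyclohepta-2,5-dien-1-ol (carbinol epimers) | CC1=C[C@H](O[Si](C)(C)C(C)(C)C)C(C)=CC(O)C1
F9 | step 11 | (3R,3aS,4R,8S,8aS)-8-[(tert-butyldimethylsilyl)oxy]-6,8a-dimethyl-3-(propan-2-yl)-1,2,3,3a,4,5,8,8a-octahydroazulene-3,4-diol | O[C@@H]1CC(C)=C[C@H](O[Si](C)(C)C(C)(C)C)[C@@]2(C)CC[C@@](O)(C(C)C)[C@H]12
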